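## Retrosynthetic overview

- Numbering (daucane) used below: C1 quaternary methyl carbon, C2–C3, C4 isopropyl carbinol, C5 ring-fusion CH, C6 ester carbon, C7, C8 methyl carbinol, C9=C10.
- Target ⇐ triol 16 (acylation of the only secondary OH) ⇐ 8,9-epoxide 13 ⇐ homoallylic diol 12; the 8,9-ene → 8-OH/9,10-ene transposition copies the late allylic oxidation.
- Ring A (five-membered) is closed last across C5–C4 (farnesane C6–C10, the bond of the second biosynthetic cyclisation). One methylative conjugate addition/aldol on cycloheptadienone 9 sets C1, C5 and C4; the C4 carbonyl replaces the olefin so that O-4 is already in place.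
- Ring B (seven-membered) is made first, by one-carbon enlargement of a six-membered carbocycle (Saegusa–Ito), as the six-membered bisabolyl stage is ring-enlarged in the presumed biogenesis.
- Order of ring formation: six-membered carbocycle (Birch-reduced cresol derivative) → ring B → ring A.

Assumption: the sense of induction of the copper–phosphoramidite catalyst in step 6 is taken by analogy with AlMe3 additions to 3-alkylcycloalkenones; if the (R)-quaternary centre forms, the mirror-image ligand is used.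

## Route

Step 1
Reactants: 1 2-hydroxy-4-methylbenzaldehyde; 2 3-methylbutan-2-one
Product: 3 (E)-1-(2-hydroxy-4-methylphenyl)-4-methylpent-1-en-3-one
Conditions: NaOH, EtOH–H2O, 0 °C → rt; then AcOH
Reagents that add atoms: none
Why: Claisen–Schmidt aldol condensation; only the methyl side of the ketone can dehydrate to the conjugated (E)-enone.

Step 2
Reactants: 3 (E)-1-(2-hydroxy-4-methylphenyl)-4-methylpent-1-en-3-one
Product: 4 (E)-1-[2-(tert-butyldimethylsilyloxy)-4-methylphenyl]-4-methylpent-1-en-3-one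
Conditions: TBSCl, imidazole, DMF, rt
Reagents that add atoms: tert-butyldimethylsilyl chloride, CC(C)(C)[Si](C)(C)Cl
Why: O-silylation of the phenol, so that the later Birch reduction delivers a regiodefined silyl enol ether.

Step 3
Reactants: 4 (E)-1-[2-(tert-butyldimethylsilyloxy)-4-methylphenyl]-4-methylpent-1-en-3-one
Product: 6 1-[2-(tert-butyldimethylsilyloxy)-4-methylcyclohexa-1,4-dien-1-yl]-4-methylpentan-3-one, via lithium enolate 5 (not isolated)
Conditions: Li (4.5 equiv), NH3(l)–THF, t-BuOH (3 equiv), −78 °C; then solid NH4Cl, pentane work-up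
Reagents that add atoms: none
Why: Birch reduction; the enone is first reduced to its lithium enolate, which shields the ketone, then the aryl silyl ether gives the 1-silyloxy-1,4-diene with the oxygen- and alkyl-bearing carbons left sp2.

Step 4
Reactants: 6 1-[2-(tert-butyldimethylsilyloxy)-4-methylcyclohexa-1,4-dien-1-yl]-4-methylpentan-3-one
Product: 7 1-[6-(tert-butyldimethylsilyloxy)-4-methylbicyclo[4.1.0]hept-3-en-1-yl]-4-methylpentan-3-one (racemic)
Conditions: Et2Zn (1.2 equiv), CH2I2 (2.4 equiv), CH2Cl2, 0 °C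
Reagents that add atoms: diiodomethane, ICI
Why: Furukawa-modified Simmons–Smith cyclopropanation is fastest at the electron-rich tetrasubstituted silyl enol ether and leaves the trisubstituted ring alkene and the ketone untouched.

Step 5
Reactants: 7 1-[6-(tert-butyldimethylsilyloxy)-4-methylbicyclo[4.1.0]hept-3-en-1-yl]-4-methylpentan-3-one
Product: 9 6-methyl-3-(4-methyl-3-oxopentyl)cyclohepta-2,5-dien-1-one, via tertiary chloroketone 8 (not isolated)
Conditions: FeCl3 (2.2 equiv), DMF, 0 °C → rt; then NaOAc, MeOH, rt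
Reagents that add atoms: none
Why: Saegusa–Ito ring expansion; FeCl3 cleaves the internal cyclopropane bond to the tertiary β-keto radical, chlorine transfer and mild loss of HCl give the ring-enlarged 3-substituted cycloheptenone (ring B) without moving the 5,6-alkene.

Step 6
Reactants: 9 6-methyl-3-(4-methyl-3-oxopentyl)cyclohepta-2,5-dien-1-one
Product: 11 (3R,3aR,8aS)-3-hydroxy-6,8a-dimethyl-3-(propan-2-yl)-2,3,3a,5,8,8a-hexahydroazulen-4(1H)-one (cis-fused), via aluminium enolate 10 (not isolated)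
Conditions: AlMe3 (1.3 equiv), Cu(OTf)2 (3 mol %), (R,S,S)-BINOL bis(1-phenylethyl)amine phosphoramidite (6 mol %), Et2O, −30 → 0 °C; aq. Rochelle salt
Reagents that add atoms: trimethylaluminium, C[Al](C)C
Why: Proposed new method: copper–phosphoramidite-catalysed enantioselective conjugate transfer of methyl from AlMe3 to C1 of the 3-substituted cycloheptenone (closest known reaction: copper-catalysed asymmetric conjugate addition of trialkylaluminium reagents to 3-alkylcyclohept-2-enones, which gives quaternary centres) forms the C5=C6 aluminium enolate regiospecifically; this enolate closes ring A by intramolecular aldol addition to the side-chain ketone through an aluminium-chelated chair transition state on the face carrying the tether (closest known reaction: conjugate addition–aldol cyclisation of keto-enones), so H-5 ends cis to the new methyl group and O-4 syn to C6.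

Step 7
Reactants: 11 (3R,3aR,8aS)-3-hydroxy-6,8a-dimethyl-3-(propan-2-yl)-2,3,3a,5,8,8a-hexahydroazulen-4(1H)-one
Product: 12 (3R,3aS,4S,8aS)-6,8a-dimethyl-3-(propan-2-yl)-1,2,3,3a,4,5,8,8a-octahydroazulene-3,4-diol
Conditions: Me4NBH(OAc)3 (5 equiv), MeCN–AcOH (1:1), −25 °C
Reagents that add atoms: none
Why: Evans–Saksena reduction; the C4 alkoxy-acetoxyborohydride delivers hydride intramolecularly to the endo face of C6=O, giving the anti-1,3-diol with C6–OH on the face of C1–Me and H-5.

Step 8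
Reactants: 12 (3R,3aS,4S,8aS)-6,8a-dimethyl-3-(propan-2-yl)-1,2,3,3a,4,5,8,8a-octahydroazulene-3,4-diol
Product: 13 (3R,3aS,4S,6R,7S,8aS)-6,7-epoxy-6,8a-dimethyl-3-(propan-2-yl)decahydroazulene-3,4-diol
Conditions: VO(acac)2 (5 mol %), t-BuOOH (1.5 equiv), CH2Cl2, 0 °C → rt
Reagents that add atoms: tert-butyl hydroperoxide, CC(C)(C)OO
Why: Hydroxyl-directed vanadium-catalysed epoxidation; the homoallylic C6–OH delivers the peroxide to the convex face of C8=C9, fixing the C8–O configuration.

Step 9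
Reactants: 13 (3R,3aS,4S,6R,7S,8aS)-6,7-epoxy-6,8a-dimethyl-3-(propan-2-yl)decahydroazulene-3,4-diol
Product: 16 (3R,3aS,4S,6R,8aS)-6,8a-dimethyl-3-(propan-2-yl)-1,2,3,3a,4,5,6,8a-octahydroazulene-3,4,6-triol, via hydroxy selenide 14 (not isolated), via selenoxide 15 (not isolated)
Conditions: (PhSe)2, NaBH4, EtOH, 70 °C; then 30% H2O2, pyridine, THF, 0 °C → rt
Reagents that add atoms: none
Why: Sharpless–Lauer epoxide-to-allylic-alcohol sequence; PhSe− opens the epoxide by SN2 at the secondary C9 (C8–O untouched), and selenoxide syn-elimination can only go toward C10, giving the C8 tertiary alcohol and the C9=C10 alkene.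

Step 10
Reactants: 16 (3R,3aS,4S,6R,8aS)-6,8a-dimethyl-3-(propan-2-yl)-1,2,3,3a,4,5,6,8a-octahydroazulene-3,4,6-triol; 17 4-acetoxybenzoyl chloride
Product: 19 [(3R,3aS,4S,6R,8aS)-3,6-dihydroxy-6,8a-dimethyl-3-(propan-2-yl)-1,2,3,3a,4,5,6,8a-octahydroazulen-4-yl] 4-hydroxybenzoate, via aryl acetate 18 (not isolated)
Conditions: pyridine, DMAP (cat.), CH2Cl2, 0 °C → rt; then K2CO3, MeOH, 0 °C
Reagents that add atoms: none
Why: Acylation occurs only at the single secondary hydroxyl (both other OH groups are tertiary); methanolysis then removes the far more labile phenyl acetate, the resulting phenoxide protecting the benzoate from cleavage.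

## Compound list

1 | 2-hydroxy-4-methylbenzaldehyde | Cc1ccc(C=O)c(O)c1 | starting material
2 | 3-methylbutan-2-one | CC(=O)C(C)C | starting material
3 | (E)-1-(2-hydroxy-4-methylphenyl)-4-methylpent-1-en-3-one | CC(C)C(=O)/C=C/c1ccc(C)cc1O | intermediate
4 | (E)-1-[2-(tert-butyldimethylsilyloxy)-4-methylphenyl]-4-methylpent-1-en-3-one | CC(C)C(=O)/C=C/c1ccc(C)cc1O[Si](C)(C)C(C)(C)C | intermediate
5 | lithium enolate of 6 (lithium 1-[2-(tert-butyldimethylsilyloxy)-4-methylcyclohexa-1,4-dien-1-yl]-4-methylpent-2-en-3-olate) | CC(C)C(O[Li])=CCC1=C(O[Si](C)(C)C(C)(C)C)CC(C)=CC1 | intermediate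
6 | 1-[2-(tert-butyldimethylsilyloxy)-4-methylcyclohexa-1,4-dien-1-yl]-4-methylpentan-3-one | CC(C)C(=O)CCC1=C(O[Si](C)(C)C(C)(C)C)CC(C)=CC1 | intermediate
7 | 1-[6-(tert-butyldimethylsilyloxy)-4-methylbicyclo[4.1.0]hept-3-en-1-yl]-4-methylpentan-3-one (racemic) | CC(C)C(=O)CCC12CC=C(C)CC1(O[Si](C)(C)C(C)(C)C)C2 | intermediate
8 | 3-chloro-6-methyl-3-(4-methyl-3-oxopentyl)cyclohept-5-en-1-one (racemic) | CC(C)C(=O)CCC1(Cl)CC=C(C)CC(=O)C1 | intermediate
9 | 6-methyl-3-(4-methyl-3-oxopentyl)cyclohepta-2,5-dien-1-one | CC(C)C(=O)CCC1=CC(=O)CC(C)=CC1 | intermediate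
10 | dimethyl{[(3S)-3,6-dimethyl-3-(4-methyl-3-oxopentyl)cyclohepta-1,5-dien-1-yl]oxy}alumane | CC(C)C(=O)CC[C@@]1(C)CC=C(C)CC(O[Al](C)C)=C1 | intermediate
11 | (3R,3aR,8aS)-3-hydroxy-6,8a-dimethyl-3-(propan-2-yl)-2,3,3a,5,8,8a-hexahydroazulen-4(1H)-one | CC(C)[C@]1(O)CC[C@@]2(C)CC=C(C)CC(=O)[C@@H]12 | intermediate
12 | (3R,3aS,4S,8aS)-6,8a-dimethyl-3-(propan-2-yl)-1,2,3,3a,4,5,8,8a-octahydroazulene-3,4-diol | CC(C)[C@]1(O)CC[C@@]2(C)CC=C(C)C[C@H](O)[C@@H]12 | intermediate
13 | (3R,3aS,4S,6R,7S,8aS)-6,7-epoxy-6,8a-dimethyl-3-(propan-2-yl)decahydroazulene-3,4-diol | CC(C)[C@]1(O)CC[C@@]2(C)C[C@@H]3O[C@]3(C)C[C@H](O)[C@@H]12 | intermediate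
14 | (3R,3aS,4S,6R,7R,8aS)-6,8a-dimethyl-7-(phenylselanyl)-3-(propan-2-yl)decahydroazulene-3,4,6-triol | CC(C)[C@]1(O)CC[C@@]2(C)C[C@@H]([Se]c3ccccc3)[C@](C)(O)C[C@H](O)[C@@H]12 | intermediate
15 | (3R,3aS,4S,6R,7R,8aS)-7-(benzeneseleninyl)-6,8a-dimethyl-3-(propan-2-yl)decahydroazulene-3,4,6-triol | CC(C)[C@]1(O)CC[C@@]2(C)C[C@@H]([Se](=O)c3ccccc3)[C@](C)(O)C[C@H](O)[C@@H]12 | intermediate
16 | (3R,3aS,4S,6R,8aS)-6,8a-dimethyl-3-(propan-2-yl)-1,2,3,3a,4,5,6,8a-octahydroazulene-3,4,6-triol | CC(C)[C@]1(O)CC[C@@]2(C)C=C[C@](C)(O)C[C@H](O)[C@@H]12 | intermediate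
17 | 4-acetoxybenzoyl chloride | CC(=O)Oc1ccc(cc1)C(Cl)=O | starting material
18 | [(3R,3aS,4S,6R,8aS)-3,6-dihydroxy-6,8a-dimethyl-3-(propan-2-yl)-1,2,3,3a,4,5,6,8a-octahydroazulen-4-yl] 4-acetoxybenzoate | CC(C)[C@]1(O)CC[C@@]2(C)C=C[C@](C)(O)C[C@H](OC(=O)c3ccc(OC(C)=O)cc3)[C@@H]12 | intermediate
19 | [(3R,3aS,4S,6R,8aS)-3,6-dihydroxy-6,8a-dimethyl-3-(propan-2-yl)-1,2,3,3a,4,5,6,8a-octahydroazulen-4-yl] 4-hydroxybenzoate (CNP0280165.1) | CC(C)[C@]1(O)CC[C@@]2(C)C=C[C@](C)(O)C[C@H](OC(=O)c3ccc(O)cc3)[C@@H]12 | target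

## Step count and risks

Total step count: 10. Longest linear sequence: 10 steps (1 → 19; 2 and 17 are purchased).

Three steps most likely to fail, each with a fallback:

Step 6 (methylative ring-A closure). AlMe3 may attack the isopropyl ketone, the aluminium enolate may be too unreactive to close the ring, or the selectivity may be poor on this skipped dienone. Fallback: set out from 9 and separate the two events.
- Ketalise the isolated saturated ketone chemoselectively (ethylene glycol, PPTS) to give 3-[2-(2-isopropyl-1,3-dioxolan-2-yl)ethyl]-6-methylcyclohepta-2,5-dien-1-one F5.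
- Run the same copper-catalysed asymmetric methyl addition with protic quench to give (3S)-3-[2-(2-isopropyl-1,3-dioxolan-2-yl)ethyl]-3,6-dimethylcyclohept-5-en-1-one F6.
- Mild acid hydrolysis gives (3S)-3,6-dimethyl-3-(4-methyl-3-oxopentyl)cyclohept-5-en-1-one F7.
- Close ring A under thermodynamic control (catalytic KOtBu, t-BuOH–THF, 0 °C); only the C5 enolate can form a five-membered ring, and the cis-fused aldol with O-4 hydrogen-bonded to C6=O is favoured. The route is rejoined at 11.

Step 3 (Birch reduction of an aryl silyl ether that also carries an enone). Risks are loss of the silyl group, over-reduction, or hydrolysis of the silyl dienol ether on work-up. Fallback: set out from 3 and replace steps 2–5.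
- Methylate the phenol (MeI, K2CO3) to give (E)-1-(2-methoxy-4-methylphenyl)-4-methylpent-1-en-3-one F1.
- Birch reduction gives the robust methyl enol ether 1-(2-methoxy-4-methylcyclohexa-1,4-dien-1-yl)-4-methylpentan-3-one F2.
- Dibromocarbene (CHBr3, KOtBu, pentane, −20 °C) adds to the enol ether to give 1-(7,7-dibromo-6-methoxy-4-methylbicyclo[4.1.0]hept-3-en-1-yl)-4-methylpentan-3-one F3.
- Silver-assisted cyclopropyl-to-allyl cation ring opening (AgBF4, aqueous acetone) gives 2-bromo-6-methyl-3-(4-methyl-3-oxopentyl)cyclohepta-2,5-dien-1-one F4.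
- Zn/AcOH (or Bu3SnH with Pd(PPh3)4) removes the vinylic bromine, and the route is rejoined at 9.

Step 9 (selenide opening on the concave face, then elimination). Attack at C9 must come from the hindered face, and PhSeO2H/H2O2 could epoxidise the new alkene. Fallback: set out from 12 and replace steps 8–9 by the direct ene oxidation. Singlet oxygen (O2, tetraphenylporphyrin, hν, CH2Cl2, 0 °C) adds to the convex face of C8=C9 with hydrogen abstraction from C10. This gives (3R,3aS,4S,6R,8aS)-6-hydroperoxy-6,8a-dimethyl-3-(propan-2-yl)-1,2,3,3a,4,5,6,8a-octahydroazulene-3,4-diol F8, which PPh3 reduces to rejoin the route at 16. Regioisomeric ene products would have to be separated.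

Further compounds
F1 | step 3 | (E)-1-(2-methoxy-4-methylphenyl)-4-methylpent-1-en-3-one | CC(C)C(=O)/C=C/c1ccc(C)cc1OC
F2 | step 3 | 1-(2-methoxy-4-methylcyclohexa-1,4-dien-1-yl)-4-methylpentan-3-one | CC(C)C(=O)CCC1=C(OC)CC(C)=CC1
F3 | step 3 | 1-(7,7-dibromo-6-methoxy-4-methylbicyclo[4.1.0]hept-3-en-1-yl)-4-methylpentan-3-one | CC(C)C(=O)CCC12CC=C(C)CC1(OC)C2(Br)Br
F4 | step 3 | 2-bromo-6-methyl-3-(4-methyl-3-oxopentyl)cyclohepta-2,5-dien-1-one | CC(C)C(=O)CCC1=C(Br)C(=O)CC(C)=CC1
F5 | step 6 | 3-[2-(2-isopropyl-1,3-dioxolan-2-yl)ethyl]-6-methylcyclohepta-2,5-dien-1-one | CC(C)C1(CCC2=CC(=O)CC(C)=CC2)OCCO1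
F6 | step 6 | (3S)-3-[2-(2-isopropyl-1,3-dioxolan-2-yl)ethyl]-3,6-dimethylcyclohept-5-en-1-one | CC(C)C1(CC[C@@]2(C)CC=C(C)CC(=O)C2)OCCO1
F7 | step 6 | (3S)-3,6-dimethyl-3-(4-methyl-3-oxopentyl)cyclohept-5-en-1-one | CC(C)C(=O)CC[C@@]1(C)CC=C(C)CC(=O)C1
F8 | step 9 | (3R,3aS,4S,6R,8aS)-6-hydroperoxy-6,8a-dimethyl-3-(propan-2-yl)-1,2,3,3a,4,5,6,8a-octahydroazulene-3,4-diol | CC(C)[C@]1(O)CC[C@@]2(C)C=C[C@](C)(OO)C[C@H](O)[C@@H]12
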